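**Assumptions**
- Atom labels C1–C20 follow ent-kaurane numbering (C6 and C7 are the lactone carbonyls; C19 and C20 are the OCH2 carbons). The target is (4R,5R,8S,9S,10R,11R,13S,15R).
- In Step 2 the quinidine-derived primary amine is assumed to give the enantiomer shown; if the sense is opposite, the quinine-derived pseudo-enantiomer is used.

**Retrosynthetic overview**
1. Guidongnin ⇒ 11,15-diketone (both carbinols from one Luche reduction) ⇒ ring D by 5-exo vinyl-radical closure of C13–C16.
2. ⇒ C8 quaternary centre by aldol of the 7,20-lactone enolate with 2-bromoacrolein (C8–C15).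
3. ⇒ rings B (δ-lactone) and C together by intramolecular Diels–Alder reaction of a C10-bound 2-silyloxydiene with the C20 acrylate (C8–C9, C13–C14).
4. ⇒ C10 quaternary centre by Ireland–Claisen rearrangement on the ring A γ-lactone (C9–C10).
5. ⇒ ring A with C4/C5 by an amine-catalysed asymmetric Michael/α-alkylation annulation of two achiral pieces (C5–C10, then C3–C4). Ring order: A (+ 6,19-lactone) → B + C → D.

**Route**

Step 1
Reactants: 1 diallyl malonate; 2 1,3-dibromopropane (3 equiv)
Product: 3 diallyl 2-(3-bromopropyl)malonate
Conditions: NaH (1.0 equiv), THF/DMF, 0 °C → rt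
Reagents that add atoms: 1,3-dibromopropane, BrCCCBr
Why: SN2 malonate alkylation; excess dihalide and one equivalent of base hold it at mono-alkylation and avoid cyclobutane formation.

Step 2
Reactants: 3 diallyl 2-(3-bromopropyl)malonate; 4 ethyl (E)-3-methyl-4-oxobut-2-enoate
Product: 5 1,1-diallyl 2-ethyl (2R,3R)-3-formyl-3-methylcyclohexane-1,1,2-tricarboxylate (CHO cis to CO2Et)
Conditions: 9-amino-9-deoxy-epi-quinidine (20 mol %), TFA (40 mol %), NaOAc (1.5 equiv), NaI (20 mol %), PhMe, 40 °C
Reagents that add atoms: none (all atoms from 3 and 4; HBr lost)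
Why: Proposed new method: the primary amine forms the iminium ion of the α-branched enal, the malonate adds to the β-carbon (C5) on the catalyst-controlled face to set the first stereocentre, and the resulting enamine closes ring A by 6-exo-tet SN2 on the tethered halide through a chair in which the bulky malonate carbon avoids the C-methyl group, giving quaternary C4 with CHO cis to CO2Et; the closest known reactions are amine-catalysed Michael/α-alkylation dominos that make three- and five-membered rings and primary-amine iminium activation of α-branched enals, and what is new is six-ring closure onto an unactivated primary halide that creates an all-carbon quaternary centre.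

Step 3
Reactants: 5
Product: 6 diallyl (3aR,7aR)-3a-methyl-1-oxo-octahydroisobenzofuran-7,7-dicarboxylate (cis-fused 6,19-γ-lactone)
Conditions: NaBH4, THF/i-PrOH, 0 °C; then PPTS, PhMe, 60 °C
Reagents that add atoms: none
Why: Chemoselective aldehyde reduction (malonate esters inert), then lactonisation of the new CH2OH onto the cis vicinal ethyl ester; this fixes the 6,19-lactone before any C20 hydroxyl exists.

Step 4
Reactants: 6
Product: 7 allyl (3aR,7aS)-3a-methyl-1-oxooctahydroisobenzofuran-7-carboxylate (epimers at the ester-bearing carbon, C10; inconsequential)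
Conditions: LiCl, H2O, DMSO, 150 °C
Reagents that add atoms: none
Why: Krapcho dealkoxycarbonylation removes one allyl ester of the malonate; the lactone CH2–O is neopentyl and inert to chloride.

Step 5
Reactants: 7
Product: 8 (3aR,7R,7aR)-7-allyl-3a-methyl-1-oxooctahydroisobenzofuran-7-carboxylic acid (CO2H cis, allyl trans to the lactone carbonyl)
Conditions: LDA (1.1 equiv), TMSCl, THF, −78 → 60 °C; then 1 M HCl
Reagents that add atoms: none
Why: Ireland–Claisen rearrangement; the less hindered ester α-H is removed (the lactone α-H sits between C4 and C10), and the allyl group is delivered to the convex face of the cis-fused bicycle, anti to the vicinal lactone carbonyl and the 1,3-related C19, setting quaternary C10 with C20 at the acid level.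

Step 6
Reactants: 8
Product: 9 (3aR,7R,7aR)-7-allyl-7-(hydroxymethyl)-3a-methylhexahydroisobenzofuran-1(3H)-one
Conditions: CDI, THF, rt; then NaBH4, H2O, 0 °C (used at once)
Reagents that add atoms: none
Why: Reduction of the acyl imidazolide is selective for the activated acid over the γ-lactone and the alkene; no stereocentre changes.

Step 7
Reactants: 9; 10 acryloyl chloride
Product: 11 [(3aR,7R,7aR)-7-allyl-3a-methyl-1-oxooctahydroisobenzofuran-7-yl]methyl acrylate
Conditions: i-Pr2NEt, CH2Cl2, −20 °C
Reagents that add atoms: acryloyl chloride, C=CC(=O)Cl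
Why: O-acylation of the primary alcohol; immediate capping removes the risk of 6,19 → 6,20 translactonisation.

Step 8
Reactants: 11
Product: 12 [(3aR,7R,7aR)-3a-methyl-1-oxo-7-(2-oxoethyl)octahydroisobenzofuran-7-yl]methyl acrylate
Conditions: O3 (1 equiv, Sudan III end-point), CH2Cl2, −78 °C; then PPh3
Reagents that add atoms: ozone, O=[O+][O-]
Why: Ozonolysis is selective for the electron-rich terminal alkene over the electron-poor acrylate.

Step 9
Reactants: 12; 13 vinylmagnesium bromide (1.1 equiv)
Product: 14 [(3aR,7R,7aR)-3a-methyl-1-oxo-7-(2-oxobut-3-en-1-yl)octahydroisobenzofuran-7-yl]methyl acrylate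
Conditions: THF, −78 °C; then 1,1′-(azodicarbonyl)dipiperidine, −78 → 0 °C (one pot)
Reagents that add atoms: vinylmagnesium bromide, C=C[Mg]Br
Why: Grignard 1,2-addition to the aldehyde (far faster than to the esters at −78 °C), then Mukaiyama oxidation of the magnesium alkoxide in the same flask gives the vinyl ketone.

Step 10
Reactants: 14
Product: 15 [(3aR,7R,7aR)-3a-methyl-1-oxo-7-[(1Z)-2-(triethylsilyloxy)buta-1,3-dien-1-yl]octahydroisobenzofuran-7-yl]methyl acrylate, i.e. C10–C9H=C11(OSiEt3)–C12H=C13H2 with C10 trans to the vinyl group
Conditions: TESOTf (1.2 equiv), Et3N (2 equiv), CH2Cl2, −78 → 0 °C; cold NaHCO3 work-up, rapid filtration through Et3N-deactivated silica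
Reagents that add atoms: triethylsilyl triflate, CC[Si](CC)(CC)OS(=O)(=O)C(F)(F)F
Why: Soft enolisation/O-silylation of the vinyl ketone, which can only enolise toward C9, gives the 2-silyloxydiene; the (Z)-enol ether places the bulky C10 away from the vinyl group, and the lactone and acrylate are not silylated under these conditions. Isolating the diene free of ammonium triflate protects it from protodesilylation in the hot step that follows.

Step 11
Reactants: 15
Product: 16 Diels–Alder adduct, a tetracyclic bis-lactone: ring A and the cis 6,19-γ-lactone as in 9; spiro at C10 to the new 7,20-δ-lactone (C10–C20H2–O–C7(=O)–C8H–C9H); ring C = C8–C9–C11(OSiEt3)=C12–C13H2–C14H2; (4R,5R,9R,10R), C8–H epimers (inconsequential)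
Conditions: BHT (cat.), PhMe (0.01 M), 160 °C, sealed base-washed tube
Reagents that add atoms: none
Why: The ester-tethered intramolecular Diels–Alder reaction forms rings B and C at once (C9–C8 and C13–C14). C9 is expected with the target configuration because the C5 branch of C10 stays equatorial on the forming lactone ring and the smaller C1 methylene lies on the side of the reacting termini. C11 is left as a regiodefined silyl enol ether.

Step 12
Reactants: 17 acrolein
Product: 18 2-bromoacrolein (used as a fresh solution)
Conditions: Br2, CH2Cl2, −20 °C; then Et3N, 0 °C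
Reagents that add atoms: bromine, BrBr
Why: Bromine addition followed by dehydrobromination.

Step 13
Reactants: 16; 18 2-bromoacrolein
Product: 19 aldol adduct: as 16 but C8 quaternary, bearing CH(OH)–C(Br)=CH2 (C15–C17); (4R,5R,8S,9S,10R), C15 epimers
Conditions: LDA (1.05 equiv), THF, −78 °C; then 18, −78 °C; AcOH quench at −78 °C
Reagents that add atoms: 2-bromoacrolein, C=C(Br)C=O
Why: Aldol addition of the ring-fusion lactone enolate (C5–H is buried between two quaternary carbons and the silyl enol ether is inert to LDA); the aldehyde adds syn to H9 because the other face is covered by the C10 substituents, as in classical cis-selective alkylation of ring-fusion enolates.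

Step 14
Reactants: 19
Product: 20 (4R,5R,8S,9S,10R)-bis-enone: C11(=O)–C12=C13 cyclohexenone and C15(=O)–C16(Br)=C17H2
Conditions: IBX, 4-methoxypyridine N-oxide, DMSO, rt
Reagents that add atoms: none
Why: IBX oxidises the C15 carbinol and, as its N-oxide complex, dehydrogenates the silyl enol ether regiospecifically to the C12=C13 enone (Saegusa-type outcome without palladium, which would engage the vinyl bromide).

Step 15
Reactants: 20
Product: 21 (4R,5R,8S,9S,10R,13S)-11,15-dioxo-6,7-seco-ent-kaur-16-ene-6,19:7,20-diolide
Conditions: Bu3SnH (1.1 equiv, syringe pump), AIBN, PhH, 80 °C, 0.01 M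
Reagents that add atoms: none
Why: Bromine abstraction gives the C16 vinyl radical, which closes 5-exo-trig onto C13 (β-carbon of the enone) on the only face it can reach, forming the bicyclo[3.2.1]octane and C13; the α-keto radical at C12 is then reduced.

Step 16
Reactants: 21
Product: 22 Guidongnin, (4R,5R,8S,9S,10R,11R,13S,15R)-11,15-dihydroxy-6,7-seco-ent-kaur-16-ene-6,19:7,20-diolide
Conditions: NaBH4, CeCl3·7H2O, MeOH, −78 → −20 °C
Reagents that add atoms: none
Why: Luche 1,2-reduction of both ketones; at C15 hydride arrives from the exo face (the endo face is blocked by H9 and the C9–C11–C12 bridge), and at C11 from the face of H9 (the opposite face is blocked by C10 and its substituents and by C14–H), giving the 15R and 11R carbinols; the lactones and the exocyclic alkene are untouched.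

**Compound list**
1 | diallyl malonate | C=CCOC(=O)CC(=O)OCC=C | starting material
2 | 1,3-dibromopropane | BrCCCBr | starting material
3 | diallyl 2-(3-bromopropyl)malonate | C=CCOC(=O)C(CCCBr)C(=O)OCC=C | intermediate
4 | ethyl (E)-3-methyl-4-oxobut-2-enoate | CCOC(=O)/C=C(\C)C=O | starting material
5 | 1,1-diallyl 2-ethyl (2R,3R)-3-formyl-3-methylcyclohexane-1,1,2-tricarboxylate | C=CCOC(=O)C1(C(=O)OCC=C)CCC[C@@](C)(C=O)[C@H]1C(=O)OCC | intermediate
6 | diallyl (3aR,7aR)-3a-methyl-1-oxo-octahydroisobenzofuran-7,7-dicarboxylate | C=CCOC(=O)C1(C(=O)OCC=C)CCC[C@@]2(C)COC(=O)[C@H]21 | intermediate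
7 | allyl (3aR,7aS)-3a-methyl-1-oxooctahydroisobenzofuran-7-carboxylate (epimers at the ester-bearing carbon) | C=CCOC(=O)C1CCC[C@@]2(C)COC(=O)[C@H]21 | intermediate
8 | (3aR,7R,7aR)-7-allyl-3a-methyl-1-oxooctahydroisobenzofuran-7-carboxylic acid | C=CC[C@@]1(CCC[C@@]2(C)COC(=O)[C@H]21)C(=O)O | intermediate
9 | (3aR,7R,7aR)-7-allyl-7-(hydroxymethyl)-3a-methylhexahydroisobenzofuran-1(3H)-one | C=CC[C@@]1(CCC[C@@]2(C)COC(=O)[C@H]21)CO | intermediate
10 | acryloyl chloride | C=CC(=O)Cl | starting material
11 | [(3aR,7R,7aR)-7-allyl-3a-methyl-1-oxooctahydroisobenzofuran-7-yl]methyl acrylate | C=CC[C@@]1(CCC[C@@]2(C)COC(=O)[C@H]21)COC(=O)C=C | intermediate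
12 | [(3aR,7R,7aR)-3a-methyl-1-oxo-7-(2-oxoethyl)octahydroisobenzofuran-7-yl]methyl acrylate | O=CC[C@@]1(CCC[C@@]2(C)COC(=O)[C@H]21)COC(=O)C=C | intermediate
13 | vinylmagnesium bromide | C=C[Mg]Br | starting material
14 | [(3aR,7R,7aR)-3a-methyl-1-oxo-7-(2-oxobut-3-en-1-yl)octahydroisobenzofuran-7-yl]methyl acrylate | C=CC(=O)C[C@@]1(CCC[C@@]2(C)COC(=O)[C@H]21)COC(=O)C=C | intermediate
15 | [(3aR,7R,7aR)-3a-methyl-1-oxo-7-[(1Z)-2-(triethylsilyloxy)buta-1,3-dien-1-yl]octahydroisobenzofuran-7-yl]methyl acrylate | C=C/C(O[Si](CC)(CC)CC)=C/[C@@]1(CCC[C@@]2(C)COC(=O)[C@H]21)COC(=O)C=C | intermediate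
16 | Diels–Alder adduct, 11-triethylsilyloxy-11-ene bis-lactone, C8–H (epimers) | CC[Si](CC)(CC)OC1=CCCC2C(=O)OC[C@]3(CCC[C@@]4(C)COC(=O)[C@H]43)[C@H]12 | intermediate
17 | acrolein | C=CC=O | starting material
18 | 2-bromoacrolein | C=C(Br)C=O | intermediate
19 | C8 aldol adduct (C15 epimers) | CC[Si](CC)(CC)OC1=CCC[C@]2(C(O)C(Br)=C)C(=O)OC[C@]3(CCC[C@@]4(C)COC(=O)[C@H]43)[C@H]12 | intermediate
20 | 11-oxo-12-ene / 15-oxo-16-bromo-16-ene bis-enone | O=C1C=CC[C@]2(C(=O)C(Br)=C)C(=O)OC[C@]3(CCC[C@@]4(C)COC(=O)[C@H]43)[C@H]12 | intermediate
21 | 11,15-dioxo-6,7-seco-ent-kaur-16-ene-6,19:7,20-diolide | C=C1[C@@H]2CC(=O)[C@H]3[C@@]4(CCC[C@@]5(C)COC(=O)[C@H]54)COC(=O)[C@]3(C2)C1=O | intermediate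
22 | Guidongnin | C=C1[C@@H]2C[C@@H](O)[C@H]3[C@@]4(CCC[C@@]5(C)COC(=O)[C@H]54)COC(=O)[C@]3(C2)[C@@H]1O | target

**Step count**
Total: 16 steps. Longest linear sequence: 15 steps (Steps 1–11 and 13–16, from diallyl malonate); Step 12 is a one-step side branch.

**Three steps most likely to fail, with fallbacks**
1. Step 2 (the proposed annulation): the enamine SN2 may be slow, or background Michael addition may erode ee. Fallback with known chemistry: diarylprolinol silyl ether iminium-catalysed Michael addition of 3 to the α-unbranched enal ethyl (E)-4-oxobut-2-enoate to set C5, then intramolecular aldehyde α-alkylation (proline or base) to close ring A, then α-methylation of the ring aldehyde enolate (KOt-Bu, MeI) anti to the vicinal ester to create C4; this converges on 5 in three steps.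
2. Step 11 (silyloxydiene IMDA): the tether forces the electronically mismatched orientation, and the facial preference at C9 against C10 is only moderately biased. Fallback: stop Step 9 at the allylic alcohol and dehydrate it (Burgess reagent) to the unpolarised (E)-buta-1,3-dienyl compound. Run the plain thermal ester-tethered Diels–Alder reaction, which is the polarity-neutral cycloaddition established for this spiro-lactone ring system. After the C8 aldol, install the C11 carbonyl and C12=C13 alkene by singlet-oxygen ene reaction of the C11=C12 alkene and dehydration of the resulting allylic hydroperoxide (Ac2O, pyridine).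
3. Step 15 (vinyl radical from an α-bromo enone): competing hydrostannation of the two enones is possible. Fallback: replace the Step 13 aldol by alkylation of the same enolate with 2,3-dibromopropene and oxidise the silyl enol ether to the enone. Cyclise the simple 2-bromoallyl vinyl radical onto the enone (well precedented for this bicyclo[3.2.1]octane), then introduce C15=O late by SeO2/t-BuOOH allylic oxidation and Dess–Martin oxidation before the same final Luche reduction.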